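## Structural features

The target is a 3-(indol-1-yl)indole. Ring A is a 1H-indole with SMe on C2 and bromine on C4, C5 and C6; ring B is an indole with bromine on C2', C4' and C6' and SMe on C3'; the only link is the N1'–C3 bond. There is no stereocentre, so no centres stand next to each other. Rotation about N1'–C3 is hindered (C2'–Br and C7'–H on one side, C2–SMe and the peri C4–Br on the other), but the structure carries no axial descriptor and nothing has to be controlled. The fragile parts are the six aryl and heteroaryl C–Br bonds (no hydrogenolysis, no halogen–metal exchange, no selective palladium- or copper-catalysed C–N coupling), the two thioethers, the 2-bromoindole of ring B and the electron-rich amino-thio-substituted pyrrole ring of ring A. The real difficulty is twofold: N1'–C3 joins two hindered sp2 atoms, and the benzo rings carry different bromine patterns (contiguous 4,5,6 in ring A, alternating 4',6' in ring B) that late bromination could not install. The key step uses the fact that C2 of ring A is bonded to S, N1 and C3, the oxidation level of a ketene dithioacetal carbon, while C3 is bonded to N1' and to C3a, whose neighbour C7a bears N1. With N1 carried as a nitro group, C3 becomes a benzylic CH2 acidified by the ortho-nitroaryl ring and by N1'; its carbanion can take up CS2 as C2, and the nitro group later closes the ring as N1.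

## Logic of the disconnections

16 ⇒ 13 (through 15 and 14). The N1–C2 bond of ring A is cut and N1 is returned to the nitro level. C2 then carries two SMe groups and ring A becomes an open tetrasubstituted alkene on a nitroarene. This keeps the oxidation-prone amino-thio-indole out of every earlier stage and leaves one self-terminating step at the end. The forward step must reduce the nitro group without touching six C–Br and three C–S bonds and must expel exactly one methanethiol, which calls for an acidic medium.

13 ⇒ 9 + 10 (key disconnection). C2–C3 and both S–CH3 bonds are cut. C2 is a one-carbon unit at the acid oxidation level bonded to two sulfur atoms, which is what 10 is; the methyl groups come from a methyl electrophile. 13 collapses to a methylene compound that already holds all six bromines, the ring B thioether and the N1'–C3 bond. The forward step needs clean deprotonation of the benzylic CH2 of 9 and attack through carbon, passing 11 and 12.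

9 ⇒ 3 + 8. The N1'–CH2 bond is cut. In 16 this bond joins two hindered sp2 atoms; in 9 its carbon is sp3 and benzylic, so an SN2 alkylation makes it without any metal. Two fragments of similar size result, each with its bromine pattern complete. Nitrogen must be the only nucleophilic site of 3 (C2' and C3' are occupied), and the displacement must tolerate the two ortho substituents of 8.

3 ⇒ 2 ⇒ 1. C2'–Br and then C3'–S are cut, the reverse of the order of electrophilic reactivity of an indole. The 4',6'-dibromo pattern is bought with 1. The forward steps must sulfenylate next to the peri bromine and then stop bromination at C2'.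

8 ⇒ 7. The benzylic C–Br bond is cut. 7 has only one kind of C(sp3)–H bond, so radical bromination has no choice of site but must stop at the monobromide.

7 ⇒ 5 (through 6) ⇒ 4. The middle aryl C–Br bond is cut back to an amino group and the two outer C–Br bonds to C–H. In 4 the amino group is para to nitro and meta to methyl, so its two ortho positions are the outer bromine positions and its own carbon becomes the middle one. The methyl group thus ends between Br and NO2, as ring A requires. The forward steps need dibromination of a deactivated aniline, including the position between NH2 and CH3, and diazotisation of a weakly basic, hindered aniline.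

## Other disconnections considered

Alternative 1: The cut removes N1'–C7a' and C3'–C3a', so the benzo ring of ring B is added as an aryne. Forward, fluoride would release the dibromoaryne from silyl triflate A3. The amine nitrogen of glycinate A2 should add to the aryne carbon remote from the flanking bromine, and the aryl anion formed next to that bromine should acylate on the ester to give indolin-3-one A1.
- In favour: two bonds and ring B in one metal-free operation, the 4',6'-pattern decided by the aryne, and no C–Br bond at risk.
- Against: A2 is a free 3-aminoindole, oxidation-prone and itself needing a synthesis that already contains the 4,5,6-tribromo pattern and C2–SMe. The N1–H of ring A and the sulfur atom are competing aryne acceptors. A3 takes several steps from a bromophenol. A1 lacks both C3'–SMe and C2'–Br, so thionation, S-methylation and a bromination in the presence of the oxidisable ring A would follow.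
- Structure: the alternative builds ring B on a finished ring A; the chosen plan builds ring A on a finished ring B. Only the chosen plan turns the hindered N1'–C3 bond into a benzylic N-alkylation.
- Mechanism: the aryne annulation closes a ring and forms two bonds in its key step, while the chosen key step closes none. On complexity gained in one step, and in avoiding a nitrobenzyl carbanion, the alternative is the better.
- Step economy: poorer, with three or more steps after A1 and two multistep precursors, against one step after 13.

Alternative 2: The cut is C2'–C3'. Forward, NaOMe would deprotonate the N–CH2CO2Me group of diester A5 and the enolate would attack the neighbouring benzoate carbonyl (5-exo-trig), giving hydroxyindole ester A4 as its stabilised enolate.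
- In favour: this Dieckmann closure is among the most dependable ways to a pyrrole ring of an indole, is driven by deprotonation of the product and raises no question of regiochemistry. In reliability of the key step it is better than the chosen plan, whose carbanion chemistry is an extension of known practice.
- Against: A4 carries CO2Me on C2' and OH on C3', neither of which belongs to 16. Hydrolysis and decarboxylation would lead to A1 and then to the same thionation, S-methylation and bromination as in alternative 1, about four steps through an air-sensitive indoxyl. A5 is a hindered tertiary amine whose assembly needs a C–N bond to C3 of ring A (aminoindole chemistry, or C–N coupling beside five C–Br bonds) and an N-alkylation between ortho substituents.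
- Structure: both plans take the bromine patterns from arene precursors, but the alternative must still solve the N–C3 bond directly.
- Mechanism: a classical enolate acylation against a new carbanion dithiocarboxylation; the alternative is safer at the key step and weaker before and after it.
- Step economy: clearly poorer.

Alternative 3: The cut is N1'–C2'. Forward, Cs2CO3 or KOtBu in DMSO would eliminate HBr from the dibromovinyl group of A7 to a bromoalkyne, and the linker nitrogen anion would add to the bromine-bearing alkyne carbon (5-endo-dig), giving bisindole A6 with the C2' bromine in place.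
- In favour: base only, no metal; the C2' bromine comes from the ring closure and not from a separate bromination. Only C3' sulfenylation would remain, the reaction type of step 1, and ring A offers no free nucleophilic carbon. The endgame is therefore as short as that of the chosen plan (equal). The ring-closure type is established for 2-(2,2-dibromovinyl)anilines, so in precedent for the key step the alternative is the better.
- Against: A7 is a diarylamine between C3 of ring A and a di-ortho-substituted aniline, so its N–C3 bond is the same unsolved problem as in alternatives 1 and 2. The dibromo-olefin needs a Ramirez olefination (CBr4, PPh3) of an aldehyde beside that amine. Under base the N1–H of ring A is ionised as well, and the late sulfenylation must leave the N–H and SMe of ring A alone.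
- Structure: the chosen plan never has to form an N–C(sp2) bond between the rings.
- Mechanism: both key steps are anionic and metal-free.
- Step economy: comparable after the key step, poorer before it because of A7.

Key step: step 7

Remarks on the chemistry (corrections and assumptions):
- Nitration of 3,4,5-tribromotoluene is not a way to the arene of 9. Its only free positions lie between CH3 and Br, so the nitro group would sit next to a bromine and the sequence would end as a 5,6,7-tribromo ring A. Ring A of 16 needs 2,3,4-tribromo-6-nitrotoluene (CH3 between Br and NO2), which steps 3 and 4 make from 3-methyl-4-nitroaniline.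
- Direct attack of N1 on C2 of the C2=C3 bond of 14 would be 5-endo-trig. Step 8 is therefore run in acid, where C3 is protonated first and nitrogen closes on the bis(methylthio)carbenium ion in a 5-exo-trig sense.
- Safety choices: the key step uses NaN(SiMe3)2 in THF at low temperature in place of NaH in DMF, a pair with a known thermal hazard. Br2, MeSCl, CCl4 and isolated diazonium salts are avoided. Methanethiol from step 8 is scrubbed with NaOCl.
- Assumption: 16 has no stereocentre, and possible hindered rotation about N1'–C3 is not specified and is left uncontrolled.

## Route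

Step 1
Reactants: 1 4,6-dibromo-1H-indole
Product: 2 4,6-dibromo-3-(methylthio)-1H-indole
Conditions: N-(methylthio)phthalimide (1.1 equiv), MgBr2 (cat.), DMAc, 90 °C
Reagents that add atoms: N-(methylthio)phthalimide, CSN1C(=O)c2ccccc2C1=O
Why: Electrophilic aromatic substitution (C3 sulfenylation of an indole) with an N-thioimide activated by catalytic MgBr2; C3 is the most nucleophilic carbon of 1, the two bromines slow but do not redirect the attack, and the product thioether should not be sulfenylated further.

Step 2
Reactants: 2 4,6-dibromo-3-(methylthio)-1H-indole
Product: 3 2,4,6-tribromo-3-(methylthio)-1H-indole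
Conditions: NBS (1.0 equiv), CH2Cl2, 0 °C → rt, dark
Reagents that add atoms: N-bromosuccinimide, BrN1C(=O)CCC1=O
Why: Electrophilic bromination of a 3-sulfenylindole, which goes to C2 because C3 is occupied and the dibrominated benzo ring is deactivated; one equivalent of NBS in a dry solvent at low temperature should avoid oxidation at sulfur.

Step 3
Reactants: 4 3-methyl-4-nitroaniline
Product: 5 2,6-dibromo-3-methyl-4-nitroaniline
Conditions: NBS (2.1 equiv), MeCN, 0 → 50 °C
Reagents that add atoms: N-bromosuccinimide, BrN1C(=O)CCC1=O
Why: Electrophilic aromatic bromination directed by the amino group; the para position is blocked by the nitro group, so both ortho positions are brominated and no other ring position is activated.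

Step 4
Reactants: 5 2,6-dibromo-3-methyl-4-nitroaniline
Product: 7 1,2,3-tribromo-4-methyl-5-nitrobenzene, via arenediazonium bromide 6 (not isolated)
Conditions: tBuONO (1.5 equiv), CuBr2 (1.2 equiv), MeCN, 0 → 60 °C
Reagents that add atoms: CuBr2, Br[Cu]Br
Why: Sandmeyer bromination with non-aqueous diazotisation by an alkyl nitrite; the weakly basic, di-ortho-substituted aniline is diazotised and the diazonium salt 6 is consumed by CuBr2 as it forms. The new bromine completes the 1,2,3-tribromo array with the methyl group between Br and NO2.

Step 5
Reactants: 7 1,2,3-tribromo-4-methyl-5-nitrobenzene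
Product: 8 1,2,3-tribromo-4-(bromomethyl)-5-nitrobenzene
Conditions: NBS (1.1 equiv), AIBN (cat.), PhCF3, 85 °C
Reagents that add atoms: N-bromosuccinimide, BrN1C(=O)CCC1=O
Why: Wohl–Ziegler radical benzylic bromination; 7 has a single kind of C(sp3)–H bond and ortho-nitro, ortho-bromo toluenes are usual substrates. Conversion is held short of completion to avoid the benzal bromide.

Step 6
Reactants: 3 2,4,6-tribromo-3-(methylthio)-1H-indole; 8 1,2,3-tribromo-4-(bromomethyl)-5-nitrobenzene
Product: 9 2,4,6-tribromo-3-(methylthio)-1-[(2,3,4-tribromo-6-nitrophenyl)methyl]-1H-indole
Conditions: K2CO3 (1.5 equiv), DMF, 0 °C → rt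
Reagents that add atoms: none
Why: SN2 N-alkylation of an indolide; the N–H of 3 is acidified by three bromines so carbonate suffices, C2' and C3' are blocked so nitrogen is the only nucleophilic site, and a benzylic bromide should be reactive enough despite its two ortho substituents.

Step 7
Reactants: 9 2,4,6-tribromo-3-(methylthio)-1-[(2,3,4-tribromo-6-nitrophenyl)methyl]-1H-indole; 10 carbon disulfide
Product: 13 2,4,6-tribromo-1-[2,2-bis(methylthio)-1-(2,3,4-tribromo-6-nitrophenyl)ethenyl]-3-(methylthio)-1H-indole, via sodium dithiocarboxylate 11 (not isolated), via methyl dithioester 12 (not isolated)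
Conditions: NaN(SiMe3)2 (1.05 equiv), THF, −78 °C; 10 (1.2 equiv), −78 → −30 °C; MeI (1.1 equiv); NaN(SiMe3)2 (1.3 equiv), −78 °C; MeI (1.5 equiv), −78 °C → rt
Reagents that add atoms: iodomethane, CI
Why: Proposed new method: NaN(SiMe3)2 should remove a benzylic proton of 9, which is acidified by the ortho nitro group (nitronate-type delocalisation, as in Reissert and Leimgruber–Batcho chemistry), by the three ring bromines and by the indol-1-yl nitrogen. The soft carbanion should add through carbon to 10, forming C2–C3 and giving dithiocarboxylate 11, and S-methylation gives dithioester 12. The remaining C3–H of 12, flanked by aryl, nitrogen and C=S, is far more acidic than that of 9, so the second charge of base gives a thioenolate that is methylated on sulfur to 13. The closest known reaction type is the base/CS2/MeI conversion of active methylene compounds (arylacetonitriles, aryl ketones, nitromethane) into ketene dithioacetals; a carbon acid activated only by an ortho-nitroaryl ring and an azole nitrogen is outside that class. No ring closes and no stereocentre remains: the sp3 centre of 11 and 12 is racemic and becomes trigonal in 13, whose alkene terminus bears two identical SMe groups, so there is no E/Z question. The step needs C-attack on 10 ahead of electron transfer from the carbanion to a nitroarene, of oxygen transfer from the neighbouring nitro group and of substitution of the bromine para to nitro. This should be secured by the low temperature, the non-nucleophilic base, the small soft electrophile and the crowding of the benzylic carbon, which disfavours dimerisation. S- over C-methylation of the thioenolate follows from soft–soft pairing and from crowding at C3; ring B has no acidic or electrophilic site and is a spectator.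

Step 8
Reactants: 13 2,4,6-tribromo-1-[2,2-bis(methylthio)-1-(2,3,4-tribromo-6-nitrophenyl)ethenyl]-3-(methylthio)-1H-indole
Product: 16 4,5,6-tribromo-2-(methylthio)-3-[2,4,6-tribromo-3-(methylthio)-1H-indol-1-yl]-1H-indole, via aniline 14 (not isolated), via 2,2-bis(methylthio)indoline 15 (not isolated)
Conditions: Fe powder (6 equiv), AcOH, 85 °C; off-gas through aq. NaOCl
Reagents that add atoms: none
Why: Béchamp-type reduction of the nitro group with Fe in AcOH, which should leave C–Br and C–S bonds intact, followed in the same flask by acid-mediated addition–elimination of the kind used in reductive cyclisations of 2-nitroaryl ketene dithioacetals. Protonation of 14 at C3 gives a bis(methylthio)carbenium ion that the amino group captures in a 5-exo-trig closure to 15. Loss of methanethiol and tautomerisation then give the aromatic ring A of the target with exactly one SMe on C2.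

## Compound list

1 | 4,6-dibromo-1H-indole | Brc1cc(Br)c2cc[nH]c2c1 | starting material
2 | 4,6-dibromo-3-(methylthio)-1H-indole | CSc1c[nH]c2cc(Br)cc(Br)c12 | intermediate
3 | 2,4,6-tribromo-3-(methylthio)-1H-indole | CSc1c(Br)[nH]c2cc(Br)cc(Br)c12 | intermediate
4 | 3-methyl-4-nitroaniline | Cc1cc(N)ccc1[N+](=O)[O-] | starting material
5 | 2,6-dibromo-3-methyl-4-nitroaniline | Cc1c(Br)c(N)c(Br)cc1[N+](=O)[O-] | intermediate
6 | 2,6-dibromo-3-methyl-4-nitrobenzenediazonium bromide | Cc1c(Br)c([N+]#N)c(Br)cc1[N+](=O)[O-].[Br-] | intermediate (not isolated)
7 | 1,2,3-tribromo-4-methyl-5-nitrobenzene (2,3,4-tribromo-6-nitrotoluene) | Cc1c(Br)c(Br)c(Br)cc1[N+](=O)[O-] | intermediate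
8 | 1,2,3-tribromo-4-(bromomethyl)-5-nitrobenzene | BrCc1c(Br)c(Br)c(Br)cc1[N+](=O)[O-] | intermediate
9 | 2,4,6-tribromo-3-(methylthio)-1-[(2,3,4-tribromo-6-nitrophenyl)methyl]-1H-indole | CSc1c(Br)n(Cc2c([N+](=O)[O-])cc(Br)c(Br)c2Br)c2cc(Br)cc(Br)c12 | intermediate
10 | carbon disulfide | S=C=S | starting material
11 | sodium 2-[2,4,6-tribromo-3-(methylthio)-1H-indol-1-yl]-2-(2,3,4-tribromo-6-nitrophenyl)ethanedithioate (racemic) | CSc1c(Br)n(C(C(=S)[S-])c2c([N+](=O)[O-])cc(Br)c(Br)c2Br)c2cc(Br)cc(Br)c12.[Na+] | intermediate (not isolated)
12 | methyl 2-[2,4,6-tribromo-3-(methylthio)-1H-indol-1-yl]-2-(2,3,4-tribromo-6-nitrophenyl)ethanedithioate (racemic) | CSC(=S)C(c1c([N+](=O)[O-])cc(Br)c(Br)c1Br)n1c(Br)c(SC)c2c(Br)cc(Br)cc21 | intermediate (not isolated)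
13 | 2,4,6-tribromo-1-[2,2-bis(methylthio)-1-(2,3,4-tribromo-6-nitrophenyl)ethenyl]-3-(methylthio)-1H-indole | CSC(SC)=C(c1c([N+](=O)[O-])cc(Br)c(Br)c1Br)n1c(Br)c(SC)c2c(Br)cc(Br)cc21 | intermediate
14 | 3,4,5-tribromo-2-{2,2-bis(methylthio)-1-[2,4,6-tribromo-3-(methylthio)-1H-indol-1-yl]ethenyl}aniline | CSC(SC)=C(c1c(N)cc(Br)c(Br)c1Br)n1c(Br)c(SC)c2c(Br)cc(Br)cc21 | intermediate (not isolated)
15 | 4,5,6-tribromo-2,2-bis(methylthio)-3-[2,4,6-tribromo-3-(methylthio)-1H-indol-1-yl]indoline (racemic) | CSC1(SC)Nc2cc(Br)c(Br)c(Br)c2C1n1c(Br)c(SC)c2c(Br)cc(Br)cc21 | intermediate (not isolated)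
16 | 4,5,6-tribromo-2-(methylthio)-3-[2,4,6-tribromo-3-(methylthio)-1H-indol-1-yl]-1H-indole | CSc1[nH]c2cc(Br)c(Br)c(Br)c2c1-n1c(Br)c(SC)c2c(Br)cc(Br)cc21 | target

## Step count and least certain steps

Total: 8 steps. Longest linear sequence: 6 steps (steps 3, 4, 5, 6, 7, 8). The indole arm (steps 1 and 2) joins at step 6.

**Step 7 (key step, proposed new method).** The most likely failure is redox decomposition of the nitrobenzyl carbanion outrunning C–C bond formation: electron transfer to unreacted nitroarene, or oxygen transfer from the adjacent nitro group. The carbanion sits on a crowded carbon between a di-ortho-substituted aryl ring and a 2-bromoindolyl group, and its addition to 10 is reversible. Substitution of the bromine para to nitro by the dithiocarboxylate is a second risk.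

The fallback uses known chemistry only. It sets out from 7 and 3 and rejoins the route at 16, taking C2 from oxalate and adding sulfur last.
- Reissert condensation of 7 with diethyl oxalate (KOEt, EtOH/Et2O) would give ethyl 3-(2,3,4-tribromo-6-nitrophenyl)-2-oxopropanoate F1.
- Alkaline H2O2 would cleave F1 to (2,3,4-tribromo-6-nitrophenyl)acetic acid F2.
- Fischer esterification (MeOH, H2SO4) would give methyl ester F3.
- Radical bromination (NBS, AIBN) would give methyl 2-bromo-2-(2,3,4-tribromo-6-nitrophenyl)acetate F4.
- N-alkylation of 3 with F4 (K2CO3, DMF) would give methyl 2-(indol-1-yl)-2-(nitroaryl)acetate F5.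
- Fe in AcOH would reduce the nitro group and the aniline would lactamise to 4,5,6-tribromo-3-[2,4,6-tribromo-3-(methylthio)-1H-indol-1-yl]indolin-2-one F6.
- Lawesson's reagent in hot toluene would convert F6 into indoline-2-thione F7.
- S-methylation of F7 (MeI, K2CO3, acetone) would give 16.

**Step 8.** The most likely failure is stalling at the aniline stage, because an unactivated ketene dithioacetal is only weakly electrophilic in AcOH. Water formed in the reduction could also capture the carbenium ion, giving hydrolysis instead of N-closure.

The fallback takes the hydrolytic path on purpose. It sets out from 13 and rejoins at 16.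
- Aqueous TFA would hydrolyse 13 to S-methyl 2-[2,4,6-tribromo-3-(methylthio)-1H-indol-1-yl]-2-(2,3,4-tribromo-6-nitrophenyl)ethanethioate F8.
- Fe in AcOH would reduce F8, and the aniline would lactamise on the thioester to oxindole F6.
- F6 would be thionated to F7 and S-methylated to 16 as described under step 7.

**Step 5.** The most likely failure is slow hydrogen abstraction from an electron-poor methyl group between two ortho substituents, leading to incomplete conversion and, on forcing, over-bromination to the benzal bromide.

The fallback replaces the radical step by ionic chemistry. It sets out from 7 and rejoins at 8.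
- Condensation of 7 with DMF dimethyl acetal (the first stage of a Leimgruber–Batcho sequence) would give (E)-N,N-dimethyl-2-(2,3,4-tribromo-6-nitrophenyl)ethenamine F9.
- NaIO4 in aqueous THF would cleave F9 to 2,3,4-tribromo-6-nitrobenzaldehyde F10.
- NaBH4 would reduce F10 to (2,3,4-tribromo-6-nitrophenyl)methanol F11.
- PBr3 would convert F11 into 8.

**Step 6.** The most likely failure is a slow SN2 displacement between a hindered, weakly nucleophilic 2-bromoindolide and a di-ortho-substituted benzyl bromide. That would leave time for base-induced self-condensation of 8, whose CH2 is acidic, or for substitution of the bromine para to nitro.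

The fallback changes the order of events. It sets out from 2 and 8 and rejoins at 9.
- The less hindered 2 would be N-alkylated with 8 (K2CO3, DMF) to give 4,6-dibromo-3-(methylthio)-1-[(2,3,4-tribromo-6-nitrophenyl)methyl]-1H-indole F12.
- NBS in CH2Cl2 would brominate F12 at C2' to give 9.

## Further compounds

F1 | step 7 | ethyl 3-(2,3,4-tribromo-6-nitrophenyl)-2-oxopropanoate | CCOC(=O)C(=O)Cc1c(Br)c(Br)c(Br)cc1[N+](=O)[O-]
F2 | step 7 | (2,3,4-tribromo-6-nitrophenyl)acetic acid | OC(=O)Cc1c(Br)c(Br)c(Br)cc1[N+](=O)[O-]
F3 | step 7 | methyl (2,3,4-tribromo-6-nitrophenyl)acetate | COC(=O)Cc1c(Br)c(Br)c(Br)cc1[N+](=O)[O-]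
F4 | step 7 | methyl 2-bromo-2-(2,3,4-tribromo-6-nitrophenyl)acetate (racemic) | COC(=O)C(Br)c1c(Br)c(Br)c(Br)cc1[N+](=O)[O-]
F5 | step 7 | methyl 2-[2,4,6-tribromo-3-(methylthio)-1H-indol-1-yl]-2-(2,3,4-tribromo-6-nitrophenyl)acetate (racemic) | COC(=O)C(c1c([N+](=O)[O-])cc(Br)c(Br)c1Br)n1c(Br)c(SC)c2c(Br)cc(Br)cc21
F6 | step 7 | 4,5,6-tribromo-3-[2,4,6-tribromo-3-(methylthio)-1H-indol-1-yl]indolin-2-one (racemic) | O=C1Nc2cc(Br)c(Br)c(Br)c2C1n1c(Br)c(SC)c2c(Br)cc(Br)cc21
F7 | step 7 | 4,5,6-tribromo-3-[2,4,6-tribromo-3-(methylthio)-1H-indol-1-yl]indoline-2-thione (racemic) | S=C1Nc2cc(Br)c(Br)c(Br)c2C1n1c(Br)c(SC)c2c(Br)cc(Br)cc21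
F8 | step 8 | S-methyl 2-[2,4,6-tribromo-3-(methylthio)-1H-indol-1-yl]-2-(2,3,4-tribromo-6-nitrophenyl)ethanethioate (racemic) | CSC(=O)C(c1c([N+](=O)[O-])cc(Br)c(Br)c1Br)n1c(Br)c(SC)c2c(Br)cc(Br)cc21
F9 | step 5 | (E)-N,N-dimethyl-2-(2,3,4-tribromo-6-nitrophenyl)ethenamine | CN(C)/C=C/c1c(Br)c(Br)c(Br)cc1[N+](=O)[O-]
F10 | step 5 | 2,3,4-tribromo-6-nitrobenzaldehyde | O=Cc1c(Br)c(Br)c(Br)cc1[N+](=O)[O-]
F11 | step 5 | (2,3,4-tribromo-6-nitrophenyl)methanol | OCc1c(Br)c(Br)c(Br)cc1[N+](=O)[O-]
F12 | step 6 | 4,6-dibromo-3-(methylthio)-1-[(2,3,4-tribromo-6-nitrophenyl)methyl]-1H-indole | CSc1cn(Cc2c([N+](=O)[O-])cc(Br)c(Br)c2Br)c2cc(Br)cc(Br)c12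
A1 | alternative 1 | 4,6-dibromo-1-[4,5,6-tribromo-2-(methylthio)-1H-indol-3-yl]indolin-3-one | CSc1[nH]c2cc(Br)c(Br)c(Br)c2c1N1CC(=O)c2c(Br)cc(Br)cc21
A2 | alternative 1 | methyl N-[4,5,6-tribromo-2-(methylthio)-1H-indol-3-yl]glycinate | CSc1[nH]c2cc(Br)c(Br)c(Br)c2c1NCC(=O)OC
A3 | alternative 1 | 2,4-dibromo-6-(trimethylsilyl)phenyl trifluoromethanesulfonate | C[Si](C)(C)c1cc(Br)cc(Br)c1OS(=O)(=O)C(F)(F)F
A4 | alternative 2 | methyl 4,6-dibromo-3-hydroxy-1-[4,5,6-tribromo-2-(methylthio)-1H-indol-3-yl]-1H-indole-2-carboxylate | CSc1[nH]c2cc(Br)c(Br)c(Br)c2c1-n1c(C(=O)OC)c(O)c2c(Br)cc(Br)cc21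
A5 | alternative 2 | methyl 2,4-dibromo-6-{(2-methoxy-2-oxoethyl)[4,5,6-tribromo-2-(methylthio)-1H-indol-3-yl]amino}benzoate | CSc1[nH]c2cc(Br)c(Br)c(Br)c2c1N(CC(=O)OC)c1cc(Br)cc(Br)c1C(=O)OC
A6 | alternative 3 | 2,4,6-tribromo-1-[4,5,6-tribromo-2-(methylthio)-1H-indol-3-yl]-1H-indole | CSc1[nH]c2cc(Br)c(Br)c(Br)c2c1-n1c(Br)cc2c(Br)cc(Br)cc21
A7 | alternative 3 | 4,5,6-tribromo-N-[3,5-dibromo-2-(2,2-dibromoethenyl)phenyl]-2-(methylthio)-1H-indol-3-amine | CSc1[nH]c2cc(Br)c(Br)c(Br)c2c1Nc1cc(Br)cc(Br)c1C=C(Br)Br
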